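**Assumptions:** locants are germacrane numbers (C1–C15; lactone O on C6, angelate on C8, C3–O–C10 bridge). Commercial (R)-(−)-linalool is taken as enantiopure; any minor C10 epimer is removed as a diastereomer after Step 3. TES = triethylsilyl, TBDPS = tert-butyldiphenylsilyl. The route is a paper design and has not been run.

## Retrosynthetic overview

1. Niveusin B ⇒ late angeloylation of the C8–OH and C15 desilylation; the THF hemiketal (ring 3) forms last, when the unmasked C10–OH adds to the C3 ketone.
2. The ten-membered carbocycle (ring 1) and the α-methylene-γ-butyrolactone (ring 2) form together by intramolecular Cr(II) Barbier allylation (C6–C7) of a (Z)-4-oxo-enal by a 2-(bromomethyl)enoate.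
3. The (Z)-4-oxo-enal (C3–C6 + C15) is carried as a 2,3-disubstituted furan; the allyl bromide comes from a Morita–Baylis–Hillman adduct of an α-silyloxy aldehyde with methyl acrylate.
4. The chain is assembled by B-alkyl Suzuki coupling of the vinyl group of (R)-linalool (supplies C10) with a 2-bromofuran; C8–O is set by L-proline α-aminoxylation.

## Route

**Step 1**
Reactants: 1, (R)-(−)-linalool
Product: 2, (R)-linalool triethylsilyl ether
Conditions: TESOTf, 2,6-lutidine, CH2Cl2, −78 → 0 °C
Reagents that add atoms: triethylsilyl triflate, CC[Si](CC)(CC)OS(=O)(=O)C(F)(F)F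
Why: Silylation of the tertiary alcohol prevents lactol formation once the C7 aldehyde is unveiled; the C10 stereocentre comes from the chiral pool and is untouched.

**Step 2**
Reactants: 2
Product: 3, (4R)-4-methyl-4-(triethylsilyloxy)hex-5-enal
Conditions: O3 (1 equiv, Sudan III end-point), pyridine, CH2Cl2, −78 °C; then PPh3
Reagents that add atoms: ozone, O=[O+][O-]
Why: Chemoselective ozonolysis; the electron-rich trisubstituted alkene is cleaved much faster than the monosubstituted vinyl group.

**Step 3** (telescoped, one purification)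
Reactants: 3
Product: 4, (2R,4R)-4-methyl-4-(triethylsilyloxy)hex-5-ene-1,2-diol
Conditions: PhNO, L-proline (20 mol %), DMSO, rt; then NaBH4, MeOH, 0 °C; then CuSO4·5H2O (30 mol %), MeOH, rt
Reagents that add atoms: nitrosobenzene, O=Nc1ccccc1
Why: Proline-catalysed enamine α-aminoxylation; the L-proline enamine is O-attacked on the acid-directed face, setting C8 as R under catalyst control, then hydride reduction of the aldehyde and Cu(II) N–O cleavage give the diol.

**Step 4**
Reactants: 4
Product: 5, (2R,4R)-4-methyl-1,2,4-tris(triethylsilyloxy)hex-5-ene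
Conditions: TESCl (2.5 equiv), imidazole, DMAP (cat.), DMF, 0 °C → rt
Reagents that add atoms: chlorotriethylsilane, CC[Si](Cl)(CC)CC
Why: Bis-silylation; the primary TES ether is the one later oxidised directly, so no separate deprotection is needed.

**Step 5**
Reactants: 6, furan-3-ylmethanol
Product: 7, tert-butyl(furan-3-ylmethoxy)diphenylsilane
Conditions: TBDPSCl, imidazole, CH2Cl2, rt
Reagents that add atoms: tert-butyldiphenylsilyl chloride, CC(C)(C)[Si](Cl)(c1ccccc1)c1ccccc1
Why: Silylation; TBDPS is chosen to survive the later acidic removal of the TES groups.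

**Step 6**
Reactants: 7
Product: 8, [(2-bromofuran-3-yl)methoxy](tert-butyl)diphenylsilane
Conditions: n-BuLi, THF, −78 °C; then BrCCl2CCl2Br, −78 °C
Reagents that add atoms: 1,2-dibromotetrachloroethane, BrC(Cl)(Cl)C(Cl)(Cl)Br
Why: Directed lithiation at furan C2 (α position, ortho to CH2OSi) then electrophilic bromination; kept cold to avoid 1,4 O→C silyl migration.

**Step 7**
Reactants: 5 and 8
Product: 9, 2-[(3S,5R)-3-methyl-3,5,6-tris(triethylsilyloxy)hexyl]-3-[(tert-butyldiphenylsilyloxy)methyl]furan
Conditions: 9-BBN, THF, 0 °C → rt; then 8, Pd(dppf)Cl2 (5 mol %), AsPh3, Cs2CO3, DMF/H2O, rt → 50 °C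
Reagents that add atoms: none
Why: Anti-Markovnikov hydroboration of the only alkene followed by B-alkyl Suzuki–Miyaura coupling makes the C2–C3 bond; no stereocentre is involved (the C10 label becomes S only through a CIP priority change).

**Step 8**
Reactants: 9
Product: 10, (2R,4S)-6-{3-[(tert-butyldiphenylsilyloxy)methyl]furan-2-yl}-4-methyl-2,4-bis(triethylsilyloxy)hexanal
Conditions: (COCl)2, DMSO, CH2Cl2, −78 → −30 °C; then i-Pr2NEt, −78 → 0 °C
Reagents that add atoms: none
Why: Swern conditions oxidise a primary TES ether directly to the aldehyde while secondary and tertiary TES ethers, TBDPS and the furan survive; the hindered base limits C8 epimerisation.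

**Step 9**
Reactants: 10 and 11, methyl acrylate
Product: 12, methyl (4R,6S)-8-{3-[(tert-butyldiphenylsilyloxy)methyl]furan-2-yl}-3-hydroxy-6-methyl-2-methylidene-4,6-bis(triethylsilyloxy)octanoate (C3 epimer mixture)
Conditions: methyl acrylate (10 equiv), DABCO (1 equiv), MeOH (cat.), neat, rt, 4–7 d
Reagents that add atoms: methyl acrylate (compound 11), C=CC(=O)OC
Why: Morita–Baylis–Hillman reaction installs C11–C13; the new carbinol (C7) is formed as a mixture but is erased in Step 10.

**Step 10**
Reactants: 12
Product: 13, methyl (2Z,4R,6S)-2-(bromomethyl)-8-{3-[(tert-butyldiphenylsilyloxy)methyl]furan-2-yl}-6-methyl-4,6-bis(triethylsilyloxy)oct-2-enoate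
Conditions: MsCl, Et3N, CH2Cl2, −20 °C; then LiBr, THF, 0 °C → rt
Reagents that add atoms: lithium bromide, [Li+].[Br-]
Why: Mesylation then SN2′ bromide displacement gives the conjugated primary allyl bromide without electrophilic bromine touching the furan; alkene geometry is not critical because the allyl-chromium equilibrates.

**Step 11**
Reactants: 13
Product: 14, methyl (2Z,4R,6S,10Z)-2-(bromomethyl)-10-[(tert-butyldiphenylsilyloxy)methyl]-6-methyl-9,12-dioxo-4,6-bis(triethylsilyloxy)dodeca-2,10-dienoate
Conditions: NBS (1.05 equiv), NaHCO3, THF/acetone/H2O, −20 °C, dark; used at once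
Reagents that add atoms: water, O
Why: Oxidative furan ring opening gives the cis-4-oxo-enal (C3 ketone, C6 aldehyde); the Z C4=C5 geometry is inherited from the ring and no pyridine or acid is present to isomerise it.

**Step 12**
Reactants: 14
Product: 15, 15-(tert-butyldiphenylsilyloxy)-3-oxo-8,10-bis(triethylsilyloxy)germacra-4Z,11(13)-dien-12,6-olide with the target configuration at C6, C7, C8 and C10 (CIP 6R,7S,8R,10S; the C7 label is S only because of the O-silyl priority)
Conditions: CrCl2 (8 equiv), THF, 2 mM, slow addition, rt; aq. NH4Cl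
Reagents that add atoms: none
Why: Intramolecular Nozaki–Hiyama/Barbier 2-(alkoxycarbonyl)allylation: the allyl-Cr(III) adds through C7 to the aldehyde only, closing the ten-membered ring, and the C6 alkoxide lactonises onto the methyl ester. C6 and C7 are set by macrocyclic substrate control from the C8–OTES centre and the Z-enone tether; the 6,7-trans lactone is the expected, not assured, outcome.

**Step 13**
Reactants: 15
Product: 16, 15-O-TBDPS-8-O-desangeloyl-niveusin B (3R,6R,7R,8R,10S)
Conditions: TFA/H2O/THF (1:1:8), 0 °C → rt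
Reagents that add atoms: none
Why: Acidic hydrolysis of both TES ethers (TBDPS survives); the freed C10–OH adds to the C3 ketone to give the five-membered hemiketal, whose C3 configuration is fixed because the one-atom O-bridge can only span the ring cis. Any unlactonised hydroxy ester from Step 12 closes here.

**Step 14**
Reactants: 16 and 17, angelic acid
Product: 18, 15-O-TBDPS-niveusin B
Conditions: 17, 2,4,6-trichlorobenzoyl chloride, Et3N, toluene, rt; then 16, 75 °C (no DMAP)
Reagents that add atoms: angelic acid (compound 17), C/C=C(/C)C(=O)O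
Why: Yamaguchi mixed-anhydride esterification acylates only the secondary C8–OH (C3–OH is a tertiary hemiketal, C15 is silylated); omitting DMAP limits angelate-to-tiglate isomerisation.

**Step 15**
Reactants: 18
Product: 19, niveusin B
Conditions: HF·pyridine, pyridine, THF, 0 °C → rt
Reagents that add atoms: none
Why: Buffered fluoride desilylation frees the C15 alcohol without affecting the α-methylene lactone, angelate or hemiketal.

## Compound list

1 | (R)-(−)-linalool | C=C[C@](C)(O)CCC=C(C)C | starting material
2 | (R)-linalool TES ether | C=C[C@](C)(O[Si](CC)(CC)CC)CCC=C(C)C | intermediate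
3 | (4R)-4-methyl-4-(triethylsilyloxy)hex-5-enal | C=C[C@](C)(O[Si](CC)(CC)CC)CCC=O | intermediate
4 | (2R,4R)-4-methyl-4-(triethylsilyloxy)hex-5-ene-1,2-diol | C=C[C@](C)(O[Si](CC)(CC)CC)C[C@@H](O)CO | intermediate
5 | (2R,4R)-4-methyl-1,2,4-tris(triethylsilyloxy)hex-5-ene | C=C[C@](C)(O[Si](CC)(CC)CC)C[C@@H](O[Si](CC)(CC)CC)CO[Si](CC)(CC)CC | intermediate
6 | furan-3-ylmethanol | OCc1ccoc1 | starting material
7 | tert-butyl(furan-3-ylmethoxy)diphenylsilane | CC(C)(C)[Si](OCc1ccoc1)(c1ccccc1)c1ccccc1 | intermediate
8 | [(2-bromofuran-3-yl)methoxy](tert-butyl)diphenylsilane | CC(C)(C)[Si](OCc1ccoc1Br)(c1ccccc1)c1ccccc1 | intermediate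
9 | Suzuki product, (3S,5R)-tris-TES hexyl furan | CC(C)(C)[Si](OCc1ccoc1CC[C@](C)(O[Si](CC)(CC)CC)C[C@@H](O[Si](CC)(CC)CC)CO[Si](CC)(CC)CC)(c1ccccc1)c1ccccc1 | intermediate
10 | (2R,4S)-α-silyloxy aldehyde | CC(C)(C)[Si](OCc1ccoc1CC[C@](C)(O[Si](CC)(CC)CC)C[C@@H](O[Si](CC)(CC)CC)C=O)(c1ccccc1)c1ccccc1 | intermediate
11 | methyl acrylate | C=CC(=O)OC | starting material
12 | MBH adduct (C7 epimers) | CC(C)(C)[Si](OCc1ccoc1CC[C@](C)(O[Si](CC)(CC)CC)C[C@@H](O[Si](CC)(CC)CC)C(O)C(=C)C(=O)OC)(c1ccccc1)c1ccccc1 | intermediate
13 | (2Z,4R,6S)-allyl bromide | CC(C)(C)[Si](OCc1ccoc1CC[C@](C)(O[Si](CC)(CC)CC)C[C@@H](O[Si](CC)(CC)CC)/C=C(\CBr)C(=O)OC)(c1ccccc1)c1ccccc1 | intermediate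
14 | (Z)-4-oxo-enal allyl bromide | O=C/C=C(/CO[Si](c1ccccc1)(c1ccccc1)C(C)(C)C)C(=O)CC[C@](C)(O[Si](CC)(CC)CC)C[C@@H](O[Si](CC)(CC)CC)/C=C(\CBr)C(=O)OC | intermediate
15 | macrocyclic 3-keto lactone | C=C1C(=O)O[C@@H]2/C=C(/CO[Si](c3ccccc3)(c3ccccc3)C(C)(C)C)C(=O)CC[C@@](C)(C[C@@H](O[Si](CC)(CC)CC)[C@@H]12)O[Si](CC)(CC)CC | intermediate
16 | 15-O-TBDPS-8-desangeloyl-niveusin B | C=C1C(=O)O[C@@H]2/C=C(/CO[Si](c4ccccc4)(c4ccccc4)C(C)(C)C)[C@@]3(O)CC[C@@](C)(C[C@@H](O)[C@@H]12)O3 | intermediate
17 | angelic acid, (Z)-2-methylbut-2-enoic acid | C/C=C(/C)C(=O)O | starting material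
18 | 15-O-TBDPS-niveusin B | C=C1C(=O)O[C@@H]2/C=C(/CO[Si](c4ccccc4)(c4ccccc4)C(C)(C)C)[C@@]3(O)CC[C@@](C)(C[C@@H](OC(=O)/C(C)=C\C)[C@@H]12)O3 | intermediate
19 | niveusin B | C=C1C(=O)O[C@@H]2/C=C(/CO)[C@@]3(O)CC[C@@](C)(C[C@@H](OC(=O)/C(C)=C\C)[C@@H]12)O3 | target

## Summary

Total steps: 15 (Step 3 is telescoped; count 16 if the N–O cleavage is run separately).
Longest linear sequence: 13 steps from (R)-linalool (Steps 1–4, 7–15).

Steps most likely to fail:

1. **Step 12, Cr(II) macrocyclisation.** Risks are ring-closure yield, Z→E isomerisation or reduction of the ene-dione, and the wrong C6/C7 facial sense (acyclic Barbier reactions of such bromides often favour the cis-lactone). Fallback: move the ring-closing bond to C3–C4. Hydroformylate the linalool vinyl group to a C3 aldehyde, form the lactone by an intermolecular Barbier reaction with (Z)-3-iodo-4-silyloxybut-2-enal (diastereomers separable), then close the ring by intramolecular Nozaki–Hiyama–Kishi coupling and oxidise the C3 carbinol to the ketone.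

2. **Step 11, furan to (Z)-4-oxo-enal.** Risks are over-oxidation, Z→E isomerisation and instability of the ene-dione beside the allyl bromide. Fallback: remove the TES groups first so that oxidation with the free C10–OH gives the stable spiro-lactol (1,6-dioxaspiro[4.4]non-3-en-2-ol, C3 already ketalised by O10), and use this masked aldehyde directly in an In- or Zn-mediated Barbier cyclisation.

3. **Step 14, late angeloylation.** Risks are a hindered 8β-OH, angelate-to-tiglate isomerisation, and 6,12→8,12 translactonisation or oxa-Michael reactions of the free 8-OH. Fallback: install the angelate before ring closure by selectively cleaving the secondary C8–OTES of bromide 13 and esterifying there, then carry the ester through Steps 11–12 and finish with one global desilylation.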